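## Structural features

The target is a labdane: a trans-fused decalin (ring A = C1–C5, C10; ring B = C5–C10) with an exocyclic methylene on C8, a six-atom chain on C9 that ends in a primary stearate at C15, and on C4 an equatorial methyl (C18) beside an axial carboxylic acid (C19). Four stereocentres are contiguous (C4–C5–C10–C9). Two of them, C4 and C10, are quaternary and are joined through C5, so C19 and the C10 methyl (C20) stand 1,3-diaxial on the β face. The fifth centre, C13, lies three bonds out in the chain, beyond the reach of induction from the ring. The fragile groups are the C8=C17 alkene (acid-promoted migration into the ring, hydrogenation), the primary stearate (hydrolysis, hydride, ylide) and, in the opposite sense, the tertiary neopentyl C19 carboxyl, which is hard to release from an ordinary alkyl ester. The real difficulty is C4: a quaternary centre whose oxidised substituent must be axial and syn to C20, next to a ring fusion that must be trans. The key step exploits the fact that C4 is a ring carbon carrying a methyl and a one-carbon carbonyl group next to the ring methylene C3. That is the pattern left when the C3 ring bond of a methyl-substituted cycloheptene oxide shifts from C19 to C4. Because the shift is anti to the departing oxygen, the face of the epoxide alone decides the configuration at C4.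

## Logic of the disconnections

**C15–O acyl bond.** Cutting the ester of 29 gives 27 and 28. The stearate is the most labile group and is therefore attached last. The forward acylation must choose the primary C15 hydroxyl over the hindered C19 acid.

**O–Si bonds at C15 and in the C19 ester.** 27 is taken back to 26, in which both oxygens carry silicon-based groups that leave in one fluoride step. The demand is that C19 be masked by a group removed at a remote atom, not by attack at the hindered carbonyl.

**C8=C17, then C8–O and C9–H.** 26 comes from ketone 25 by methylenation, 25 from alcohol 24, and 24 from alkene 22 by hydroboration. The exocyclic alkene is made late and so never meets borane or Lewis acid. The hydroboration must deliver hydrogen to C9 from the α face, opposite C20.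

**C9–C11.** Cutting this bond splits 22 into enol triflate 15 and zinc reagent 21 (made from 20). All chain carbons and C13 arrive in one convergent sp2–sp3 coupling. The demand is a coupling at a triflate flanked by the quaternary C10.

**Chain fragment.** 20 goes back to acid 19 (loss of the carboxyl carbon), 19 to 17 (cleavage of the trisubstituted alkene) and 17 to 16. C13 is bought from the chiral pool with the correct configuration. The chain must lose exactly four carbons, one more than alkene cleavage removes, so that five chain carbons plus C16 remain.

**Functional group changes at C9 and C19.** 15 derives from ester 13, 13 from acid 12, and 12 from aldehyde 11. C9 can enolise only toward C8, so the triflate is regiodefined. The acid is esterified because neither the zinc reagent nor borane tolerates it free.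

**C3–C4 (key).** In 11 the C3–C4 bond is cut and C3 is reattached to C19, which returns as a ring member carrying the epoxide oxygen: this is 10. Ring A and the C4 quaternary centre are thus traded for a seven-membered ring with one trisubstituted epoxide. The forward step needs the β-epoxide and needs the ring bond, not the C19 hydrogen, to migrate. A configurational check of 10 and 11 against 29 (C4, C5, C10) shows that anti migration from the β-epoxide gives the required C4 epimer, so no structure had to be corrected. The C9 carbonyl is kept as the free ketone in both compounds: an acetal there would add two steps and would put a BF3-labile, cation-stabilising group into the rearrangement.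

**Epoxide C–O bonds.** 10 goes back to alkene 8 through bromohydrin 9. Direct peracid epoxidation is expected on the α face, so the oxygen is brought in as water anti to an α-bromonium ion.

**C4=C19.** Ring-closing metathesis takes 8 back to diene 7. The two alkene arms must be trans on the cyclohexanone so that the ring fusion is trans.

**C10–C1 and C5–C4.** 7 is cut into silyl enol ether 3 and iodide 5 (from 4), and 3 is cut to enone 1 and an isopropenyl nucleophile. One catalytic asymmetric conjugate addition sets C5, and C5 then directs the alkylation at C10. The enolate must be kept regiodefined, which is why it is stored as 3, and the electrophile is used as the iodide because the bromide is too sluggish.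

## Other disconnections considered

**Alternative 1:** The cut is at C10–C20 and C5–C6, with no ring formed. In the forward step a methylzinc reagent, under copper–carbene catalysis, adds to the β-carbon of enone ester A1 (methyl 3-oxocyclohex-1-ene-1-carboxylate), and the zinc enolate is trapped by an allyl halide to give A2 (methyl 2-allyl-1-methyl-3-oxocyclohexane-1-carboxylate, allyl trans to ester).
- In its favour: catalytic asymmetric conjugate methylation of an activated, β-substituted cyclic enone is among the most dependable ways to make a quaternary centre. The allyl electrophile is activated. On both points it is better than steps 1 and 3 here, which use an alkenyl Grignard reagent and an unactivated iodide.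
- Against it: A2 holds only ring A. Ring B must still be annulated from the ester and allyl arms. The C4 ketone must be turned into the methyl/carboxyl quaternary centre over several steps. The C9 chain and the C8 methylene are still to come.
- Comparison: the trans selectivity of the enolate trapping rests on the same principle as step 3, so the two plans are equal there. On step economy after the key step the chosen plan is ahead, because the rearrangement forms ring A and C4 in one stereospecific event.

**Alternative 2:** The cut is at C5–C10 and C8–C9, both rings at once. In the forward step the trienal A3 (E-enal, E,E-silyloxydiene, with C4 already quaternary) undergoes an intramolecular Diels–Alder reaction, thermally or with an alkylaluminium chloride, to give octalin A4 (C8 silyl ether, C9 aldehyde, C6=C7 alkene).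
- In its favour: two rings, two C–C bonds and up to four stereocentres form in one step. C9 already carries the first chain carbon and C8 an oxygen for the later methylene. After the key step this is better than the five-step C8/C9 sequence used here.
- Against it: A3 needs an acyclic quaternary stereocentre at C4 in enantiopure form, which is hard to make. The dienophile is a β,β-disubstituted enal and is sluggish. The silyloxydiene is sensitive to the Lewis acid that the dienophile would need. The trans fusion and the facial control by C4 depend on one transition-state geometry out of several.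
- Comparison: the alternative wins on bond-forming power. The chosen plan wins on the robustness of its intermediates and on stereospecific control of C4, where the alternative relies on stereoselection. Overall step counts would probably be similar, because A3 needs a long linear assembly.

**Alternative 3:** The cut is at C1–C10. In the forward step a potassium alkoxide base forms the phenoxide of bromo phenol A5, and its methyl-bearing ortho carbon displaces the bromide to give the bicyclic 2,4-dienone A6.
- In its favour: the starting materials are cheap aromatics, the ring closure is a plain intramolecular SN2 reaction without transition metal, and the product has its carbonyl at C9. On that last point it equals 11, and its ring closure is simpler than any in the chosen route.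
- Against it: C4 must again be set beforehand, here as a benzylic quaternary ester. C10 is induced by C4 across the planar C5, which is weak 1,3-control. The 2,4-dienone is prone to dimerisation and to dienone–phenol rearrangement. C5=C6 must later be reduced to the trans fusion and C7=C8 saturated or used, which adds redox steps.
- Comparison: equal on the placement of the C9 oxygen. The chosen plan is better on stereocontrol at C4, C5 and C10 and avoids the extra redox steps.

Key step: step 6

Assumption: the acyl group is octadecanoyl, and commercial stearoyl chloride (28) is used as the acylating agent.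
Remark: labdane numbering (C1–C20) is used for all ring intermediates. The chain reagent must carry five chain carbons plus C16, so steps 11 and 12 remove one carbon more than alkene cleavage of 16 would.

## Route

Step 1
Reactants: 1 2-methylcyclohex-2-en-1-one
Product: 3 trimethyl{[(3S)-2-methyl-3-(prop-1-en-2-yl)cyclohex-1-en-1-yl]oxy}silane, via bromomagnesium enolate 2 (not isolated)
Conditions: CH2=C(CH3)MgBr (1.3 equiv), Cu(OTf)2 (4 mol %), chiral imidazolinium carbene precursor (5 mol %, antipode chosen for the 3S adduct), Et2O, −30 °C; then Me3SiCl, Et3N, DMPU, −30 °C → rt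
Reagents that add atoms: isopropenylmagnesium bromide, C=C(C)[Mg]Br; chlorotrimethylsilane, C[Si](C)(C)Cl
Why: Copper-catalysed asymmetric conjugate addition of a Grignard reagent to an α-methyl cyclic enone; the chiral carbene–copper complex selects the enone face and so sets C5, and O-silylation of the magnesium enolate stores the regiodefined C9–C10 enolate for step 3.

Step 2
Reactants: 4 5-bromopent-1-ene
Product: 5 5-iodopent-1-ene
Conditions: NaI, acetone, reflux
Reagents that add atoms: sodium iodide, [Na+].[I-]
Why: Finkelstein halide exchange, driven by precipitation of NaBr; the iodide is needed because the hindered enolate of step 3 reacts too slowly with the bromide.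

Step 3
Reactants: 3 trimethyl{[(3S)-2-methyl-3-(prop-1-en-2-yl)cyclohex-1-en-1-yl]oxy}silane; 5 5-iodopent-1-ene
Product: 7 (2S,3S)-2-methyl-2-(pent-4-en-1-yl)-3-(prop-1-en-2-yl)cyclohexan-1-one, via lithium enolate 6 (not isolated)
Conditions: MeLi (1.05 equiv), THF, 0 °C → rt; then DMPU, 5 (1.5 equiv), −78 → 0 °C
Reagents that add atoms: none
Why: Regiospecific lithium enolate generation from a silyl enol ether, then SN2 C-alkylation; the isopropenyl group sits pseudoaxial to avoid allylic strain with the C10 methyl, so the iodide attacks the opposite face and C10 is set with pentenyl trans to isopropenyl, the relationship that becomes the trans ring fusion.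

Step 4
Reactants: 7 (2S,3S)-2-methyl-2-(pent-4-en-1-yl)-3-(prop-1-en-2-yl)cyclohexan-1-one
Product: 8 (4aS,9aS)-4a,9-dimethyl-1,2,3,4a,5,6,7,9a-octahydro-4H-benzo[7]annulen-4-one (trans-fused; C4=C19 alkene, C9 ketone)
Conditions: second-generation Grubbs catalyst (H2IMes)(PCy3)Cl2Ru=CHPh (5 mol %), CH2Cl2 (0.01 M), 40 °C
Reagents that add atoms: none
Why: Ring-closing metathesis of a monosubstituted with a 1,1-disubstituted alkene to a trisubstituted cycloheptene, driven by loss of ethene; the two arms are trans-diequatorial on the cyclohexanone chair and no stereocentre is touched.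

Step 5
Reactants: 8 (4aS,9aS)-4a,9-dimethyl-1,2,3,4a,5,6,7,9a-octahydro-4H-benzo[7]annulen-4-one
Product: 10 4β,19β-epoxide of 8 (oxygen syn to the C10 methyl), via bromohydrin 9 (not isolated)
Conditions: NBS, THF/H2O (4:1), 0 °C; then K2CO3, MeOH, rt
Reagents that add atoms: water, O
Why: Bromohydrin formation followed by base closure (intramolecular Williamson reaction); the bromonium ion should form on the α face away from the axial C10 methyl and water opens it anti from the β face, so displacement of bromide puts the epoxide oxygen on the β face at both C4 and C19, and either bromohydrin regioisomer converges on 10.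

Step 6
Reactants: 10 4β,19β-epoxide of 8
Product: 11 4β-formyl-4α,10β-dimethyl-trans-decalin-9-one (1,4a-dimethyl-5-oxodecahydronaphthalene-1-carbaldehyde, 5α-H, axial aldehyde)
Conditions: BF3·OEt2 (1.1 equiv), CH2Cl2, −78 °C, 15 min; aq. NaHCO3
Reagents that add atoms: none
Why: Meinwald (semipinacol) rearrangement of a trisubstituted cycloalkene oxide, the closest known class being the Lewis-acid conversion of 1-methylcycloalkene oxides into ring-contracted 1-methylcycloalkanecarbaldehydes. BF3 binds the epoxide oxygen and the C4–O bond lengthens toward the tertiary, methyl-bearing C4; as charge builds there the C19–C3 ring bond shifts to C4 and C19 becomes the boron-bound oxocarbenium ion, that is, the aldehyde. Ring A is therefore closed by a suprafacial 1,2-alkyl shift that contracts the seven-membered ring to six, not by cyclisation of a chain. The one new stereocentre, C4, is fixed by the epoxide face alone: C3 enters anti to the departing β oxygen, which puts C19 axial on the β face, syn to C20, and leaves C18 equatorial, while C5 and C10 are spectators. The step needs the alkyl shift to win over hydride shift from C19 (which would give the cycloheptanone), over proton loss to allylic alcohols and over full ionisation to a free cation. It is favoured by release of cycloheptane strain into a chair trans-decalin, by the flexibility of the seven-membered ring, which lets the C3–C19 bond turn antiperiplanar to the breaking C–O bond, and by low temperature in a non-nucleophilic solvent. The free C9 ketone mildly disfavours charge build-up at C5 and, unlike an acetal, offers nothing for BF3 to open.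

Step 7
Reactants: 11 4β-formyl-4α,10β-dimethyl-trans-decalin-9-one
Product: 12 4α,10β-dimethyl-9-oxo-trans-decalin-4β-carboxylic acid (C19 acid)
Conditions: NaClO2, NaH2PO4, 2-methylbut-2-ene, t-BuOH/H2O, rt
Reagents that add atoms: sodium chlorite, [Na+].[O-]Cl=O
Why: Pinnick oxidation; chlorous acid oxidises even neopentyl aldehydes without touching the ketone, and the quaternary C4 cannot epimerise.

Step 8
Reactants: 12 4α,10β-dimethyl-9-oxo-trans-decalin-4β-carboxylic acid
Product: 13 2-(trimethylsilyl)ethyl ester of 12
Conditions: Me3SiCH2CH2OH, PPh3, DIAD, THF, 0 °C → rt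
Reagents that add atoms: 2-(trimethylsilyl)ethanol, C[Si](C)(C)CCO
Why: Mitsunobu esterification; the hindered carboxylate acts only as an oxygen nucleophile at the activated primary carbon, so the crowded carbonyl is never attacked, and the ester can later be removed at silicon.

Step 9
Reactants: 13 2-(trimethylsilyl)ethyl ester of 12
Product: 15 C8=C9 enol trifluoromethanesulfonate of 13 (triflate on C9), via potassium enolate 14 (not isolated)
Conditions: KN(SiMe3)2, THF, −78 °C; then PhNTf2, −78 → 0 °C
Reagents that add atoms: N-phenylbis(trifluoromethanesulfonimide), O=S(=O)(N(c1ccccc1)S(=O)(=O)C(F)(F)F)C(F)(F)F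
Why: Enolate O-sulfonylation; C10 is quaternary, so the ketone can enolise only toward C8, and the ester has no α-hydrogen.

Step 10
Reactants: 16 (S)-citronellol
Product: 17 (S)-tert-butyl[(3,7-dimethyloct-6-en-1-yl)oxy]diphenylsilane
Conditions: t-BuPh2SiCl, imidazole, CH2Cl2, rt
Reagents that add atoms: tert-butyl(chloro)diphenylsilane, CC(C)(C)[Si](Cl)(c1ccccc1)c1ccccc1
Why: Silylation of a primary alcohol; the robust silyl ether survives the oxidative and radical steps that follow, and C13 is untouched.

Step 11
Reactants: 17 (S)-tert-butyl[(3,7-dimethyloct-6-en-1-yl)oxy]diphenylsilane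
Product: 19 (S)-6-[(tert-butyldiphenylsilyl)oxy]-4-methylhexanoic acid, via aldehyde 18 (not isolated)
Conditions: O3, MeCN/H2O (9:1), 0 °C; then NaClO2, NaH2PO4, 2-methylbut-2-ene, 0 °C → rt
Reagents that add atoms: ozone, [O-][O+]=O; sodium chlorite, [Na+].[O-]Cl=O
Why: Ozonolysis in aqueous acetonitrile gives the aldehyde directly (water intercepts the carbonyl oxide), and Pinnick oxidation in the same flask gives the acid; the stereocentre is two carbons from the reacting site.

Step 12
Reactants: 19 (S)-6-[(tert-butyldiphenylsilyl)oxy]-4-methylhexanoic acid
Product: 20 (R)-tert-butyl[(5-iodo-3-methylpentyl)oxy]diphenylsilane (descriptor changes by priority only)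
Conditions: PhI(OAc)2, I2, cyclohexane, hν (tungsten lamp), reflux
Reagents that add atoms: iodine, II
Why: Suárez iododecarboxylation (a Hunsdiecker-type radical reaction): the acyl hypoiodite loses CO2 and the primary radical is trapped by iodine far faster than it can abstract hydrogen, which removes the extra carbon and leaves the five-carbon chain.

Step 13
Reactants: 15 C8=C9 enol trifluoromethanesulfonate of 13; 20 (R)-tert-butyl[(5-iodo-3-methylpentyl)oxy]diphenylsilane
Product: 22 2-(trimethylsilyl)ethyl (13S)-15-[(tert-butyldiphenylsilyl)oxy]-17-norlabd-8-en-19-oate, via alkylzinc iodide 21 (not isolated)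
Conditions: 20, Zn dust (activated with BrCH2CH2Br and Me3SiCl), LiCl, THF, 40 °C; then 15, Pd(dppf)Cl2 (5 mol %), THF/NMP, 60 °C
Reagents that add atoms: none
Why: Negishi sp3–sp2 cross-coupling; the bidentate ferrocenylphosphine on palladium favours reductive elimination over β-hydride elimination, the zinc reagent tolerates the ester, and C13 is remote from the metal.

Step 14
Reactants: 22 2-(trimethylsilyl)ethyl (13S)-15-[(tert-butyldiphenylsilyl)oxy]-17-norlabd-8-en-19-oate
Product: 24 2-(trimethylsilyl)ethyl (13S)-15-[(tert-butyldiphenylsilyl)oxy]-8α-hydroxy-17-norlabdan-19-oate (9α-H), via 8α-alkylborane 23 (not isolated)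
Conditions: BH3·THF, THF, 0 °C → rt; then NaOH, H2O2, 0 °C → rt
Reagents that add atoms: hydrogen peroxide, OO
Why: Hydroboration–oxidation; boron goes to the less substituted C8 and hydrogen to C9 in a syn addition on the α face, opposite the axial C10 methyl, which sets C9 with the chain equatorial, and oxidation proceeds with retention; the hindered ester is not reduced.

Step 15
Reactants: 24 2-(trimethylsilyl)ethyl (13S)-15-[(tert-butyldiphenylsilyl)oxy]-8α-hydroxy-17-norlabdan-19-oate
Product: 25 2-(trimethylsilyl)ethyl (13S)-15-[(tert-butyldiphenylsilyl)oxy]-8-oxo-17-norlabdan-19-oate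
Conditions: Dess–Martin periodinane, NaHCO3, CH2Cl2, rt
Reagents that add atoms: none
Why: Dess–Martin oxidation under buffered, non-epimerising conditions; the equatorial C9 chain is also the thermodynamic arrangement next to the ketone.

Step 16
Reactants: 25 2-(trimethylsilyl)ethyl (13S)-15-[(tert-butyldiphenylsilyl)oxy]-8-oxo-17-norlabdan-19-oate
Product: 26 2-(trimethylsilyl)ethyl (13S)-15-[(tert-butyldiphenylsilyl)oxy]labd-8(17)-en-19-oate
Conditions: Ph3PCH3Br, KOtBu, toluene, rt → 70 °C
Reagents that add atoms: methyltriphenylphosphonium bromide, C[P+](c1ccccc1)(c1ccccc1)c1ccccc1.[Br-]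
Why: Wittig methylenation of a ring ketone; the hindered ester and the silyl ether are inert to the ylide, and any enolisation returns the more stable equatorial C9 epimer.

Step 17
Reactants: 26 2-(trimethylsilyl)ethyl (13S)-15-[(tert-butyldiphenylsilyl)oxy]labd-8(17)-en-19-oate
Product: 27 (13S)-15-hydroxylabd-8(17)-en-19-oic acid
Conditions: Bu4NF, THF, rt → 45 °C; aq. NH4Cl
Reagents that add atoms: none
Why: Fluoride desilylation; the silyl ether is cleaved at silicon and the silylethyl ester fragments with loss of ethene, so the crowded C19 carbonyl is never attacked and the exocyclic alkene meets no acid.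

Step 18
Reactants: 27 (13S)-15-hydroxylabd-8(17)-en-19-oic acid; 28 stearoyl chloride
Product: 29 (13S)-15-(octadecanoyloxy)labd-8(17)-en-19-oic acid (target)
Conditions: 28 (1.2 equiv), pyridine, DMAP (cat.), CH2Cl2, 0 °C → rt; then H2O, NaHCO3, rt; dilute acid work-up
Reagents that add atoms: none
Why: Nucleophile-catalysed O-acylation of the primary alcohol; the neopentyl C19 acid cannot be esterified under these conditions, and any mixed anhydride it forms passes its stearoyl group on to the alcohol or is hydrolysed at the unhindered carbonyl on work-up.

## Compound list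

1 | 2-methylcyclohex-2-en-1-one | CC1=CCCCC1=O | starting material
2 | bromomagnesium (3S)-2-methyl-3-(prop-1-en-2-yl)cyclohex-1-en-1-olate (formed in the flask) | CC1=C(O[Mg]Br)CCC[C@H]1C(C)=C | intermediate
3 | trimethyl{[(3S)-2-methyl-3-(prop-1-en-2-yl)cyclohex-1-en-1-yl]oxy}silane | CC1=C(O[Si](C)(C)C)CCC[C@H]1C(C)=C | intermediate
4 | 5-bromopent-1-ene | C=CCCCBr | starting material
5 | 5-iodopent-1-ene | C=CCCCI | intermediate
6 | lithium (3S)-2-methyl-3-(prop-1-en-2-yl)cyclohex-1-en-1-olate (formed in the flask) | CC1=C(O[Li])CCC[C@H]1C(C)=C | intermediate
7 | (2S,3S)-2-methyl-2-(pent-4-en-1-yl)-3-(prop-1-en-2-yl)cyclohexan-1-one | O=C1CCC[C@@H](C(C)=C)[C@]1(C)CCCC=C | intermediate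
8 | (4aS,9aS)-4a,9-dimethyl-1,2,3,4a,5,6,7,9a-octahydro-4H-benzo[7]annulen-4-one (trans-fused; C4=C19 alkene, C9 ketone) | O=C1CCC[C@H]2C(C)=CCCC[C@]12C | intermediate
9 | 19α-bromo-4β-hydroxy derivative of 8 (tertiary alcohol at C4, secondary bromide at C19; formed in the flask) | O=C1CCC[C@H]2[C@@](C)(O)[C@H](Br)CCC[C@]12C | intermediate
10 | 4β,19β-epoxide of 8 (oxygen syn to the C10 methyl; trans-fused 6–7 keto epoxide) | O=C1CCC[C@H]2[C@@]3(C)O[C@H]3CCC[C@]12C | intermediate
11 | 4β-formyl-4α,10β-dimethyl-trans-decalin-9-one (1,4a-dimethyl-5-oxodecahydronaphthalene-1-carbaldehyde, 5α-H) | O=C[C@@]1(C)CCC[C@@]2(C)[C@H]1CCCC2=O | intermediate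
12 | 4α,10β-dimethyl-9-oxo-trans-decalin-4β-carboxylic acid | OC(=O)[C@@]1(C)CCC[C@@]2(C)[C@H]1CCCC2=O | intermediate
13 | 2-(trimethylsilyl)ethyl 4α,10β-dimethyl-9-oxo-trans-decalin-4β-carboxylate | C[Si](C)(C)CCOC(=O)[C@@]1(C)CCC[C@@]2(C)[C@H]1CCCC2=O | intermediate
14 | potassium C8=C9 enolate of 13 (formed in the flask) | C[Si](C)(C)CCOC(=O)[C@@]1(C)CCC[C@@]2(C)[C@H]1CCC=C2O[K] | intermediate
15 | C8=C9 enol trifluoromethanesulfonate of 13 (triflate on C9) | C[Si](C)(C)CCOC(=O)[C@@]1(C)CCC[C@@]2(C)[C@H]1CCC=C2OS(=O)(=O)C(F)(F)F | intermediate
16 | (S)-citronellol | CC(C)=CCC[C@H](C)CCO | starting material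
17 | (S)-tert-butyl[(3,7-dimethyloct-6-en-1-yl)oxy]diphenylsilane | CC(C)=CCC[C@H](C)CCO[Si](c1ccccc1)(c1ccccc1)C(C)(C)C | intermediate
18 | (S)-6-[(tert-butyldiphenylsilyl)oxy]-4-methylhexanal (formed in the flask) | O=CCC[C@H](C)CCO[Si](c1ccccc1)(c1ccccc1)C(C)(C)C | intermediate
19 | (S)-6-[(tert-butyldiphenylsilyl)oxy]-4-methylhexanoic acid | OC(=O)CC[C@H](C)CCO[Si](c1ccccc1)(c1ccccc1)C(C)(C)C | intermediate
20 | (R)-tert-butyl[(5-iodo-3-methylpentyl)oxy]diphenylsilane | ICC[C@H](C)CCO[Si](c1ccccc1)(c1ccccc1)C(C)(C)C | intermediate
21 | {(R)-5-[(tert-butyldiphenylsilyl)oxy]-3-methylpentyl}zinc iodide (formed in the flask) | I[Zn]CC[C@H](C)CCO[Si](c1ccccc1)(c1ccccc1)C(C)(C)C | intermediate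
22 | 2-(trimethylsilyl)ethyl (13S)-15-[(tert-butyldiphenylsilyl)oxy]-17-norlabd-8-en-19-oate | C[Si](C)(C)CCOC(=O)[C@@]1(C)CCC[C@@]2(C)[C@H]1CCC=C2CC[C@H](C)CCO[Si](c1ccccc1)(c1ccccc1)C(C)(C)C | intermediate
23 | 8α-boryl adduct of 22 (monoalkylborane, 9α-H; formed in the flask) | B[C@@H]1CC[C@@H]2[C@](C)(CCC[C@]2(C)C(=O)OCC[Si](C)(C)C)[C@H]1CC[C@H](C)CCO[Si](c1ccccc1)(c1ccccc1)C(C)(C)C | intermediate
24 | 2-(trimethylsilyl)ethyl (13S)-15-[(tert-butyldiphenylsilyl)oxy]-8α-hydroxy-17-norlabdan-19-oate | O[C@@H]1CC[C@@H]2[C@](C)(CCC[C@]2(C)C(=O)OCC[Si](C)(C)C)[C@H]1CC[C@H](C)CCO[Si](c1ccccc1)(c1ccccc1)C(C)(C)C | intermediate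
25 | 2-(trimethylsilyl)ethyl (13S)-15-[(tert-butyldiphenylsilyl)oxy]-8-oxo-17-norlabdan-19-oate | O=C1CC[C@@H]2[C@](C)(CCC[C@]2(C)C(=O)OCC[Si](C)(C)C)[C@H]1CC[C@H](C)CCO[Si](c1ccccc1)(c1ccccc1)C(C)(C)C | intermediate
26 | 2-(trimethylsilyl)ethyl (13S)-15-[(tert-butyldiphenylsilyl)oxy]labd-8(17)-en-19-oate | C=C1CC[C@@H]2[C@](C)(CCC[C@]2(C)C(=O)OCC[Si](C)(C)C)[C@H]1CC[C@H](C)CCO[Si](c1ccccc1)(c1ccccc1)C(C)(C)C | intermediate
27 | (13S)-15-hydroxylabd-8(17)-en-19-oic acid | C=C1CC[C@@H]2[C@](C)(CCC[C@]2(C)C(=O)O)[C@H]1CC[C@H](C)CCO | intermediate
28 | stearoyl chloride (octadecanoyl chloride) | CCCCCCCCCCCCCCCCCC(=O)Cl | starting material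
29 | (13S)-15-(octadecanoyloxy)labd-8(17)-en-19-oic acid, (4S,5R,9S,10R,13S) | C=C1CC[C@@H]2[C@](C)(CCC[C@]2(C)C(=O)O)[C@H]1CC[C@H](C)CCOC(=O)CCCCCCCCCCCCCCCCC | target

## Step count and least certain steps

Total: 18 steps. Longest linear sequence: 14 steps (1 → 3 → 7 → 8 → 10 → 11 → 12 → 13 → 15 → 22 → 24 → 25 → 26 → 27 → 29). The chain fragment (16 → 20) takes 3 steps and joins at step 13; the iodide 5 takes 1 step.

**Step 6 (key step).** The most likely failure is migration of the C19 hydrogen in place of the C3 ring bond. Both bonds lie at a similar angle to the breaking C4–O bond in the epoxide, and the rotation that aligns the hydrogen gives the cycloheptanone. Proton loss from C18 or C5 to allylic alcohols, and full ionisation to a free cation with loss of stereospecificity at C4, are the other risks. A bulkier oxophilic promoter such as MeAl(OAr)2 (Ar = 4-bromo-2,6-di-tert-butylphenyl) is the first change of conditions to try.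
Fallback (sets out from 8, returns at 11): peracid epoxidation of 8 on the open α face should give the α-epoxide F1. HBr in Et2O (or MgBr2·OEt2) should open it at tertiary C4 with inversion to the 4β-bromo-19α-ol F2. One equivalent of EtMgBr at −78 °C should deprotonate the alcohol to the bromomagnesium alkoxide F3. On warming in toluene F3 should undergo the halohydrin-salt ring contraction, the C3–C19 bond moving anti to the leaving β-bromide, to give 11. C4 is inverted twice, so the same epimer results, and the migrating bond is chosen by antiperiplanarity to a discrete leaving group. Closure back to F1 is the competing path and returns reusable material.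

**Step 1.** The likely failures are low enantioselectivity or incomplete conversion, because a branched alkenyl Grignard reagent meets an α-substituted enone that binds copper poorly, and competing 1,2-addition.
Fallback (sets out from 1, returns at 7): the addition is run with CuBr·SMe2 (5 mol %) and Me3SiCl without chiral ligand to give the racemic silyl enol ether F4. The conditions of step 3 then give the racemic lithium enolate F5 and the racemic trans ketone F6. The enantiomers of F6 are separated by preparative chromatography on a chiral stationary phase, and the (2S,3S) enantiomer is 7.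

**Step 3.** The likely failure is slow C-alkylation of a hindered tetrasubstituted enolate by an unactivated iodide. That would allow proton transfer between product and enolate (loss of regiocontrol, polyalkylation) and elimination of the iodide.
Fallback (sets out from 3, returns at 7): a Mukaiyama aldol addition of 3 to pent-4-enal (TiCl4, CH2Cl2, −78 °C) should form the C10–C1 bond anti to the isopropenyl group and give the β-hydroxy ketone F7 (C1 epimers). PhOC(S)Cl, pyridine and DMAP convert it to the thionocarbonate F8. Barton–McCombie deoxygenation (Bu3SnH, AIBN, toluene, 80 °C) removes the C1 oxygen to give 7; the C1 radical has no favourable cyclisation mode onto either alkene.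

**Step 5.** The likely failure is poor facial selectivity in bromonium formation and opening on the flexible seven-membered ring, which would give the α-epoxide or a mixture.
Fallback (sets out from 8, returns at 10): peracid epoxidation gives the α-epoxide F1. Dilute HClO4 in aqueous THF should open it at tertiary C4 with inversion to the 4β,19α-diol F9. MsCl and Et3N sulfonylate only the secondary hydroxyl to give the mesylate F10. K2CO3 in MeOH then closes the tertiary alkoxide onto C19 with inversion to 10. If peracid instead attacks the β face, it gives 10 directly.

**Step 13.** The likely failure is slow oxidative addition and transmetalation at a triflate flanked by the quaternary C10. That would leave time for protodezincation and for reduction of the triflate through β-hydride elimination.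
Fallback (sets out from 20 and 15, returns at 22): iodine–lithium exchange on 20 (t-BuLi, Et2O, −78 °C) gives the alkyllithium F11. CuI converts it to the lithium dialkylcuprate F12. F12 should substitute the enol triflate 15 directly (organocuprate–enol triflate coupling, THF, −20 °C) to give 22 without a palladium cycle.

## Further compounds

F1 | step 6 | 4α,19α-epoxide of 8 (oxygen anti to the C10 methyl) | O=C1CCC[C@H]2[C@]3(C)O[C@@H]3CCC[C@]12C
F2 | step 6 | 4β-bromo-19α-hydroxy derivative of 8 (tertiary bromide, secondary alcohol) | O=C1CCC[C@H]2[C@@](C)(Br)[C@H](O)CCC[C@]12C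
F3 | step 6 | bromomagnesium alkoxide of F2 | O=C1CCC[C@H]2[C@@](C)(Br)[C@H](O[Mg]Br)CCC[C@]12C
F4 | step 1 | racemic trimethyl{[2-methyl-3-(prop-1-en-2-yl)cyclohex-1-en-1-yl]oxy}silane | CC1=C(O[Si](C)(C)C)CCCC1C(C)=C
F5 | step 1 | racemic lithium 2-methyl-3-(prop-1-en-2-yl)cyclohex-1-en-1-olate | CC1=C(O[Li])CCCC1C(C)=C
F6 | step 1 | racemic trans-2-methyl-2-(pent-4-en-1-yl)-3-(prop-1-en-2-yl)cyclohexan-1-one (relative configuration drawn) | O=C1CCC[C@@H](C(C)=C)[C@]1(C)CCCC=C
F7 | step 3 | (2R,3S)-2-(1-hydroxypent-4-en-1-yl)-2-methyl-3-(prop-1-en-2-yl)cyclohexan-1-one (carbinol epimers) | O=C1CCC[C@@H](C(C)=C)[C@]1(C)C(O)CCC=C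
F8 | step 3 | O-phenyl thionocarbonate of F7 | O=C1CCC[C@@H](C(C)=C)[C@]1(C)C(OC(=S)Oc2ccccc2)CCC=C
F9 | step 5 | 4β,19α-dihydroxy derivative of 8 (trans-diol) | O=C1CCC[C@H]2[C@@](C)(O)[C@H](O)CCC[C@]12C
F10 | step 5 | 19α-methanesulfonate of F9 | O=C1CCC[C@H]2[C@@](C)(O)[C@H](OS(C)(=O)=O)CCC[C@]12C
F11 | step 13 | {(S)-5-[(tert-butyldiphenylsilyl)oxy]-3-methylpentyl}lithium | [Li]CC[C@H](C)CCO[Si](c1ccccc1)(c1ccccc1)C(C)(C)C
F12 | step 13 | lithium bis{(R)-5-[(tert-butyldiphenylsilyl)oxy]-3-methylpentyl}cuprate | [Li+].[Cu-](CC[C@H](C)CCO[Si](c1ccccc1)(c1ccccc1)C(C)(C)C)CC[C@H](C)CCO[Si](c1ccccc1)(c1ccccc1)C(C)(C)C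
A1 | alternative 1 | methyl 3-oxocyclohex-1-ene-1-carboxylate | COC(=O)C1=CC(=O)CCC1
A2 | alternative 1 | methyl 2-allyl-1-methyl-3-oxocyclohexane-1-carboxylate (allyl trans to ester) | COC(=O)[C@@]1(C)CCCC(=O)[C@@H]1CC=C
A3 | alternative 2 | methyl (2S,6E)-2-[(1E,3E)-4-(tert-butyldimethylsilyloxy)buta-1,3-dien-1-yl]-2,6-dimethyl-8-oxooct-6-enoate | O=C/C=C(\C)CCC[C@](C)(C(=O)OC)/C=C/C=C/O[Si](C)(C)C(C)(C)C
A4 | alternative 2 | trans-fused octalin with C8 silyl ether, C9 aldehyde, C6=C7 alkene and C19 methyl ester | CC(C)(C)[Si](C)(C)O[C@H]1C=C[C@@H]2[C@](C)(CCC[C@]2(C)C(=O)OC)[C@H]1C=O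
A5 | alternative 3 | methyl (S)-5-bromo-2-(3-hydroxy-2-methylphenyl)-2-methylpentanoate | COC(=O)[C@@](C)(CCCBr)c1cccc(O)c1C
A6 | alternative 3 | bicyclic cyclohexa-2,4-dienone with quaternary C10 and C4 (C9 ketone, C19 methyl ester) | COC(=O)[C@@]1(C)CCC[C@]2(C)C(=O)C=CC=C12
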